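Ring A, the trioxygenated ring, is numbered C1 (aroyl), C2 (OH), C3 (H), C4 (OH), C5 (prenyl), C6 (OMe). Everything rests on cutting it at two neighbouring atoms, the C1–carbonyl bond and the C6–O bond. Because the aroyl carbon and the single methylated oxygen sit side by side, a C1–C6 aryne can accept the vanilloyl group and a carboxylate oxygen in one fluoride-triggered operation, giving an ortho-hydroxy ketone whose only free OH is the one to be methylated. The aryne precursor is a 2-silylaryl triflate bearing the C5 prenyl group and MOM ethers at C2 and C4; its partner is MOM-protected vanillic acid as its caesium salt.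

Key step: step 8

Remarks on the chemistry:
- The target is achiral and its only alkene carries two identical methyl groups, so no stereochemical element has to be set.
- The precursor is assembled with silicon introduced before prenyl, so that no benzylic-allylic CH2 is present when the second strong base is used.
- The doubly ortho-substituted diethylcarbamate is removed reductively, not by hydrolysis.

Step 1
Reactants: 1 phloroglucinol (benzene-1,3,5-triol)
Product: 2 3,5-bis(methoxymethoxy)phenol
Conditions: MOMCl (2.0 equiv), i-Pr2NEt, THF, 0 °C to rt; chromatography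
Reagents that add atoms: chloromethyl methyl ether (MOMCl), COCCl
Why: O-alkylation of phenols with an α-chloro ether (acetal formation) is statistical here, but the three hydroxyls are equivalent, so only the degree of alkylation has to be controlled and the bis-ether should be separable from the mono- and tris-ethers.

Step 2
Reactants: 2 3,5-bis(methoxymethoxy)phenol
Product: 3 3,5-bis(methoxymethoxy)phenyl N,N-diethylcarbamate
Conditions: ClC(O)NEt2, K2CO3, MeCN, reflux
Reagents that add atoms: N,N-diethylcarbamoyl chloride, CCN(CC)C(Cl)=O
Why: O-carbamoylation of the phenoxide (nucleophilic acyl substitution) installs the strongest ortho-directing group available, and the base-stable MOM ethers are untouched.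

Step 3
Reactants: 3 3,5-bis(methoxymethoxy)phenyl N,N-diethylcarbamate
Product: 5 3,5-bis(methoxymethoxy)-2-(trimethylsilyl)phenyl N,N-diethylcarbamate, via aryllithium 4 (not isolated)
Conditions: s-BuLi, TMEDA, THF, −78 °C; then TMSCl, −78 °C to rt
Reagents that add atoms: chlorotrimethylsilane, C[Si](C)(C)Cl
Why: In this directed ortho-metalation the carbamate cooperates with a flanking OMOM group, so deprotonation should occur at one of the two symmetry-equivalent carbons between them rather than between the two acetals, and the cold aryllithium is silylated before an anionic Fries shift can begin.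

Step 4
Reactants: 5 3,5-bis(methoxymethoxy)-2-(trimethylsilyl)phenyl N,N-diethylcarbamate; 6 prenyl bromide (1-bromo-3-methylbut-2-ene)
Product: 8 3,5-bis(methoxymethoxy)-2-(3-methylbut-2-en-1-yl)-6-(trimethylsilyl)phenyl N,N-diethylcarbamate, via aryllithium 7 (not isolated)
Conditions: s-BuLi, TMEDA, THF, −78 °C; then CuBr·SMe2 (10 mol %), 6, −78 to −20 °C
Reagents that add atoms: prenyl bromide (6), CC(C)=CCBr
Why: A second directed ortho-metalation at the one remaining carbamate-flanked carbon, followed by copper-assisted allylic substitution at the unhindered primary carbon of the bromide, should give the linear prenyl arene.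

Step 5
Reactants: 8 3,5-bis(methoxymethoxy)-2-(3-methylbut-2-en-1-yl)-6-(trimethylsilyl)phenyl N,N-diethylcarbamate
Product: 9 3,5-bis(methoxymethoxy)-2-(3-methylbut-2-en-1-yl)-6-(trimethylsilyl)phenol
Conditions: LiAlH4, THF, 0 to 50 °C; Rochelle-salt work-up (pH ≥ 7)
Reagents that add atoms: none
Why: Reductive cleavage of the aryl O-carbamate by hydride needs no bulky nucleophile at the doubly ortho-substituted centre and spares the acetals, the trisubstituted alkene and the C–Si bond, while the non-acidic work-up protects the electron-rich arylsilane from protodesilylation.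

Step 6
Reactants: 9 3,5-bis(methoxymethoxy)-2-(3-methylbut-2-en-1-yl)-6-(trimethylsilyl)phenol
Product: 10 3,5-bis(methoxymethoxy)-2-(3-methylbut-2-en-1-yl)-6-(trimethylsilyl)phenyl trifluoromethanesulfonate
Conditions: Tf2O, pyridine, CH2Cl2, −20 to 0 °C
Reagents that add atoms: trifluoromethanesulfonic anhydride, O=S(=O)(OS(=O)(=O)C(F)(F)F)C(F)(F)F
Why: O-sulfonylation of an ortho-silyl phenol with triflic anhydride is the standard entry to ortho-silylaryl triflates, and the cold pyridine-buffered medium should leave the acetals, alkene and arylsilane intact.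

Step 7
Reactants: 11 vanillic acid (4-hydroxy-3-methoxybenzoic acid)
Product: 13 3-methoxy-4-(methoxymethoxy)benzoic acid, via MOM ester 12 (not isolated)
Conditions: MOMCl (2.5 equiv), i-Pr2NEt, CH2Cl2, 0 °C to rt; then NaOH, MeOH/H2O, rt; 1 M HCl to pH 4, 0 °C
Reagents that add atoms: chloromethyl methyl ether (MOMCl), COCCl; sodium hydroxide (supplies the carboxyl OH oxygen), [Na+].[OH-]
Why: Double O-alkylation followed by saponification of the much more labile acyloxymethyl ester should return the acid with the aryl MOM ether intact, provided the acidification is brief, cold and stops at pH 4.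

Step 8
Reactants: 10 3,5-bis(methoxymethoxy)-2-(3-methylbut-2-en-1-yl)-6-(trimethylsilyl)phenyl trifluoromethanesulfonate; 13 3-methoxy-4-(methoxymethoxy)benzoic acid
Product: 16 [2-hydroxy-4,6-bis(methoxymethoxy)-3-(3-methylbut-2-en-1-yl)phenyl][3-methoxy-4-(methoxymethoxy)phenyl]methanone, via caesium carboxylate 14 (not isolated), via aryne 15 (not isolated)
Conditions: 13 (2 equiv), Cs2CO3 (1 equiv), MeOH, rt, evaporate, dry in vacuo; then 10 (1 equiv), CsF (3 equiv), THF, sealed tube, 110 °C; aq. NH4Cl
Reagents that add atoms: none
Why: Fluoride removes the silyl group and the resulting C1 anion expels triflate from C6 to give the C1–C6 aryne 15; the carboxylate oxygen of 14 adds to C6, and the C1 aryl anion so formed attacks the new ester carbonyl through a four-membered alkoxide that opens to the ortho-acyl phenoxide, a net insertion into the acid C–O bond that forms the C6–O and C1–C(=O) bonds. The closest known reaction type is the fluoride-induced insertion of arynes from ortho-silylaryl triflates into the C–O bond of carboxylic acids, which gives ortho-hydroxyaryl ketones and is mechanistically an anionic 1,3 O-to-C acyl shift of the ortho-Fries type. No ring is closed and no stereocentre is created, so neither a mode of closure nor facial control arises. The selectivity needed is regiochemical, oxygen at C6 and acyl at C1: the σ-withdrawing OMOM group on C2, directly beside the triple bond, should polarise and distort the aryne so that the nucleophile attacks the remote terminus C6 and charge develops at C1 next to that oxygen, which is expected to outweigh the modest steric shielding of C6 by the C5 prenyl group. Acyl transfer must also outrun protonation of the aryl anion, which would stop at the aryl ester, and this is why the pre-dried caesium salt in aprotic THF replaces the free acid. Keeping the triflate as the limiting component against excess carboxylate, together with the hindered, ketone-chelated nature of the product phenoxide, should suppress its arylation by a second aryne.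

Step 9
Reactants: 16 [2-hydroxy-4,6-bis(methoxymethoxy)-3-(3-methylbut-2-en-1-yl)phenyl][3-methoxy-4-(methoxymethoxy)phenyl]methanone
Product: 17 [2-methoxy-4,6-bis(methoxymethoxy)-3-(3-methylbut-2-en-1-yl)phenyl][3-methoxy-4-(methoxymethoxy)phenyl]methanone
Conditions: MeI, K2CO3, DMF, rt to 40 °C
Reagents that add atoms: iodomethane, CI
Why: This Williamson O-methylation needs no selectivity because the C6 phenol is the only free hydroxyl, and a polar aprotic medium should overcome its hydrogen bond to the ketone and the flanking prenyl group.

Step 10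
Reactants: 17 [2-methoxy-4,6-bis(methoxymethoxy)-3-(3-methylbut-2-en-1-yl)phenyl][3-methoxy-4-(methoxymethoxy)phenyl]methanone
Product: 18 [4,6-dihydroxy-2-methoxy-3-(3-methylbut-2-en-1-yl)phenyl](4-hydroxy-3-methoxyphenyl)methanone (CNP0197938.0)
Conditions: HCl (about 1 M) in MeOH/H2O, rt to 40 °C
Reagents that add atoms: none
Why: Acid-catalysed acetal methanolysis removes all three MOM ethers while the aryl methyl ethers and the ketone are inert, and mild temperature with close monitoring should keep the C4 phenol from adding to the prenyl alkene.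

Compound list
1 | phloroglucinol (benzene-1,3,5-triol) | Oc1cc(O)cc(O)c1 | starting material
2 | 3,5-bis(methoxymethoxy)phenol | COCOc1cc(O)cc(OCOC)c1 | intermediate
3 | 3,5-bis(methoxymethoxy)phenyl N,N-diethylcarbamate | CCN(CC)C(=O)Oc1cc(OCOC)cc(OCOC)c1 | intermediate
4 | {2-[(diethylcarbamoyl)oxy]-4,6-bis(methoxymethoxy)phenyl}lithium (aryllithium from 3, formed in the flask) | [Li]c1c(OC(=O)N(CC)CC)cc(OCOC)cc1OCOC | intermediate
5 | 3,5-bis(methoxymethoxy)-2-(trimethylsilyl)phenyl N,N-diethylcarbamate | CCN(CC)C(=O)Oc1cc(OCOC)cc(OCOC)c1[Si](C)(C)C | intermediate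
6 | prenyl bromide (1-bromo-3-methylbut-2-ene) | CC(C)=CCBr | starting material
7 | {2-[(diethylcarbamoyl)oxy]-4,6-bis(methoxymethoxy)-3-(trimethylsilyl)phenyl}lithium (aryllithium from 5, formed in the flask) | CCN(CC)C(=O)Oc1c([Li])c(OCOC)cc(OCOC)c1[Si](C)(C)C | intermediate
8 | 3,5-bis(methoxymethoxy)-2-(3-methylbut-2-en-1-yl)-6-(trimethylsilyl)phenyl N,N-diethylcarbamate | CCN(CC)C(=O)Oc1c(CC=C(C)C)c(OCOC)cc(OCOC)c1[Si](C)(C)C | intermediate
9 | 3,5-bis(methoxymethoxy)-2-(3-methylbut-2-en-1-yl)-6-(trimethylsilyl)phenol | Oc1c(CC=C(C)C)c(OCOC)cc(OCOC)c1[Si](C)(C)C | intermediate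
10 | 3,5-bis(methoxymethoxy)-2-(3-methylbut-2-en-1-yl)-6-(trimethylsilyl)phenyl trifluoromethanesulfonate (aryne precursor) | COCOc1cc(OCOC)c([Si](C)(C)C)c(OS(=O)(=O)C(F)(F)F)c1CC=C(C)C | intermediate
11 | vanillic acid (4-hydroxy-3-methoxybenzoic acid) | COc1cc(C(=O)O)ccc1O | starting material
12 | methoxymethyl 3-methoxy-4-(methoxymethoxy)benzoate (formed in the flask) | COCOC(=O)c1ccc(OCOC)c(OC)c1 | intermediate
13 | 3-methoxy-4-(methoxymethoxy)benzoic acid | COCOc1ccc(C(=O)O)cc1OC | intermediate
14 | caesium 3-methoxy-4-(methoxymethoxy)benzoate (dried, used crude) | COCOc1ccc(C(=O)[O-])cc1OC.[Cs+] | intermediate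
15 | 1,2-didehydro-3,5-bis(methoxymethoxy)-6-(3-methylbut-2-en-1-yl)benzene (the C1–C6 aryne of ring A, formed in the flask) | COCOC1=CC(OCOC)=C(CC=C(C)C)C#C1 | intermediate
16 | [2-hydroxy-4,6-bis(methoxymethoxy)-3-(3-methylbut-2-en-1-yl)phenyl][3-methoxy-4-(methoxymethoxy)phenyl]methanone | COCOc1cc(OCOC)c(C(=O)c2ccc(OCOC)c(OC)c2)c(O)c1CC=C(C)C | intermediate
17 | [2-methoxy-4,6-bis(methoxymethoxy)-3-(3-methylbut-2-en-1-yl)phenyl][3-methoxy-4-(methoxymethoxy)phenyl]methanone | COCOc1cc(OCOC)c(C(=O)c2ccc(OCOC)c(OC)c2)c(OC)c1CC=C(C)C | intermediate
18 | [4,6-dihydroxy-2-methoxy-3-(3-methylbut-2-en-1-yl)phenyl](4-hydroxy-3-methoxyphenyl)methanone | COc1cc(C(=O)c2c(O)cc(O)c(CC=C(C)C)c2OC)ccc1O | target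

Total step count: 10. Longest linear sequence: 9 steps (steps 1 to 6, then 8, 9 and 10, from phloroglucinol); the vanillic acid branch joins after one step.

Steps most likely to fail

Step 8. What may go wrong: addition of the carboxylate at the wrong aryne terminus (C1 instead of C6), protonation of the aryl anion before the acyl shift, or arylation of the product phenoxide by further aryne. The fallback is a bromine–lithium-exchange-triggered anionic ortho-Fries rearrangement, in which the position of the halogen fixes the regiochemistry. It sets out from carbamate 3 and returns to the route at ketone 16.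
- Carbamate 3 is ortho-lithiated (s-BuLi, TMEDA, THF, −78 °C) and quenched with BrCCl2CCl2Br to give 2-bromo-3,5-bis(methoxymethoxy)phenyl N,N-diethylcarbamate F1.
- The other carbamate-flanked carbon is deprotonated with lithium 2,2,6,6-tetramethylpiperidide (LiTMP, THF, −78 °C; an amide base avoids bromine–lithium exchange) and alkylated with prenyl bromide 6 (CuBr·SMe2 cat.) to give 2-bromo-3,5-bis(methoxymethoxy)-6-(3-methylbut-2-en-1-yl)phenyl N,N-diethylcarbamate F2.
- LiAlH4 (THF, 0 °C to rt, conditions under which the aryl bromide should persist) releases 2-bromo-3,5-bis(methoxymethoxy)-6-(3-methylbut-2-en-1-yl)phenol F3.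
- Esterification with acid 13 (EDC·HCl, DMAP, CH2Cl2) gives 2-bromo-3,5-bis(methoxymethoxy)-6-(3-methylbut-2-en-1-yl)phenyl 3-methoxy-4-(methoxymethoxy)benzoate F4.
- n-BuLi (THF, −95 to −78 °C, then warming) exchanges bromine for lithium at C1, and the acyl group moves from the C6 oxygen to C1 to give 16.

Step 4. What may go wrong: sluggish coupling of the encumbered aryl metal with the prenyl electrophile, attack at the tertiary end of the allyl system, or an anionic Fries shift of the carbamate on warming. The fallback sets out from 5 and returns at 8. The same lithiation is followed by trapping with the smaller, symmetrical allyl bromide to give 2-allyl-3,5-bis(methoxymethoxy)-6-(trimethylsilyl)phenyl N,N-diethylcarbamate F5. Olefin cross-metathesis with 2-methyl-2-butene (second-generation Grubbs catalyst, (H2IMes)(PCy3)Cl2Ru=CHPh, CH2Cl2, 40 °C) then converts the allyl into the prenyl group of 8.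

Step 10. What may go wrong: acid-promoted addition of the C4 phenol to the prenyl alkene (chroman formation) or hydration of the alkene during acetal cleavage. The fallback sets out from 17 and returns at 18 by a non-protic exchange of protecting groups. TMSOTf with 2,2'-bipyridyl (CH2Cl2, 0 °C to rt) converts the three aryl MOM ethers into aryl silyl ethers, giving [2-methoxy-3-(3-methylbut-2-en-1-yl)-4,6-bis(trimethylsilyloxy)phenyl][3-methoxy-4-(trimethylsilyloxy)phenyl]methanone F6. Water (or K2CO3 in MeOH) then hydrolyses the silyl ethers to 18 under essentially neutral conditions.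

Further compounds
F1 | step 8 | 2-bromo-3,5-bis(methoxymethoxy)phenyl N,N-diethylcarbamate | CCN(CC)C(=O)Oc1cc(OCOC)cc(OCOC)c1Br
F2 | step 8 | 2-bromo-3,5-bis(methoxymethoxy)-6-(3-methylbut-2-en-1-yl)phenyl N,N-diethylcarbamate | CCN(CC)C(=O)Oc1c(CC=C(C)C)c(OCOC)cc(OCOC)c1Br
F3 | step 8 | 2-bromo-3,5-bis(methoxymethoxy)-6-(3-methylbut-2-en-1-yl)phenol | Oc1c(CC=C(C)C)c(OCOC)cc(OCOC)c1Br
F4 | step 8 | 2-bromo-3,5-bis(methoxymethoxy)-6-(3-methylbut-2-en-1-yl)phenyl 3-methoxy-4-(methoxymethoxy)benzoate | COCOc1ccc(C(=O)Oc2c(CC=C(C)C)c(OCOC)cc(OCOC)c2Br)cc1OC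
F5 | step 4 | 2-allyl-3,5-bis(methoxymethoxy)-6-(trimethylsilyl)phenyl N,N-diethylcarbamate | CCN(CC)C(=O)Oc1c(CC=C)c(OCOC)cc(OCOC)c1[Si](C)(C)C
F6 | step 10 | [2-methoxy-3-(3-methylbut-2-en-1-yl)-4,6-bis(trimethylsilyloxy)phenyl][3-methoxy-4-(trimethylsilyloxy)phenyl]methanone | COc1cc(C(=O)c2c(O[Si](C)(C)C)cc(O[Si](C)(C)C)c(CC=C(C)C)c2OC)ccc1O[Si](C)(C)C
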